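**Plan**
- Ring A carries O5 and O8 para to each other, H at C6 and O at C7, and is fused to ring C through C4a–C8a. A squaric acid monoester adduct delivers exactly this pattern, so the first cut is C4a–C5 (ring A back to a 4-hydroxycyclobutenone) and the second is C8–C8a (metalated pyranone plus cyclobutenedione).
- Further cuts: C2–C1' (Negishi coupling), the 4'-O–prenyl bond and the O8–methyl bond. Ring C is bought as a 3-hydroxy-4-pyranone, ring B as a phenol.
- Forward: ring C is arylated at C2, magnesiated at C6 and joined to the four-carbon dione; heating builds ring A (4π opening, 6π closure); O8 is methylated; fluoride frees O3 and O7.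
- O3 and O7 both travel as 2-(trimethylsilyl)ethyl ethers, so the acid-labile 4'-prenyl ether never meets acid.
- The target has no stereocentre and no stereogenic alkene; the carbinol centre of the cyclobutenone is racemic and is erased in the key step.

Key step: step 7

Remark: prenyl = 3-methylbut-2-en-1-yl. Compounds 12, 15 and 17 are racemates whose single stereocentre is lost later; their SMILES show one enantiomer.

**Step 1**
Reactants: 1 pyromeconic acid (3-hydroxy-4H-pyran-4-one)
Product: 2 3-[2-(trimethylsilyl)ethoxy]-4H-pyran-4-one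
Conditions: Me3SiCH2CH2OH, PPh3, DIAD, THF, 0 °C → rt
Reagents that add atoms: 2-(trimethylsilyl)ethanol, C[Si](C)(C)CCO
Why: Mitsunobu etherification, for which the enolic 3-hydroxyl (about as acidic as a phenol) is a suitable acid partner; the ether tolerates amide bases and is later cleaved by fluoride.

**Step 2**
Reactants: 3 4-iodophenol; 4 prenyl bromide (1-bromo-3-methylbut-2-ene)
Product: 5 1-iodo-4-(prenyloxy)benzene
Conditions: K2CO3, acetone, reflux
Reagents that add atoms: none
Why: Williamson ether synthesis of a phenoxide with a reactive primary allylic bromide, which should give O-alkylation only under carbonate conditions.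

**Step 3**
Reactants: 2 3-[2-(trimethylsilyl)ethoxy]-4H-pyran-4-one; 5 1-iodo-4-(prenyloxy)benzene
Product: 8 2-[4-(prenyloxy)phenyl]-3-[2-(trimethylsilyl)ethoxy]-4H-pyran-4-one, via C2-magnesiated pyranone 6 (not isolated), via C2-zincated pyranone 7 (not isolated)
Conditions: TMPMgCl·LiCl, THF, −40 °C; ZnCl2, −40 °C → rt; 5, Pd(OAc)2 (2 mol %), SPhos (4 mol %), 40 °C
Reagents that add atoms: none
Why: Directed magnesiation then Negishi cross-coupling: C2–H lies between the ring oxygen and the alkoxy group and is the most acidic, best-coordinated site for the hindered amide base, and oxidative addition of the aryl iodide to zerovalent palladium should be far faster than ionisation of the trisubstituted allylic aryl ether.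

**Step 4**
Reactants: 9 squaric acid (3,4-dihydroxycyclobut-3-ene-1,2-dione)
Product: 11 3,4-bis[2-(trimethylsilyl)ethoxy]cyclobut-3-ene-1,2-dione, via squaryl dichloride 10 (not isolated)
Conditions: (COCl)2, DMF (cat.), CH2Cl2, reflux, then evaporation; Me3SiCH2CH2OH, iPr2NEt, CH2Cl2, 0 °C → rt
Reagents that add atoms: 2-(trimethylsilyl)ethanol, C[Si](C)(C)CCO
Why: Acid chloride formation followed by alcoholysis (addition–elimination on the vinylogous acid chloride) under amine buffering gives the diester without the hot strong acid of direct esterification, which the β-silylethyl group would not tolerate.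

**Step 5**
Reactants: 11 3,4-bis[2-(trimethylsilyl)ethoxy]cyclobut-3-ene-1,2-dione
Product: 13 3-[2-(trimethylsilyl)ethoxy]cyclobut-3-ene-1,2-dione, via hydroxycyclobutenone 12 (not isolated)
Conditions: LiAlH(OtBu)3, THF, −78 → −20 °C, aqueous work-up; then conc. HCl (cat.), CH2Cl2, 0 °C
Reagents that add atoms: none
Why: Hydride 1,2-addition followed by acid-catalysed 1,3-carbonyl transposition, the standard conversion of a squarate diester into a semisquarate: the bulky hydride stops after one addition, and brief catalytic acid ionises the carbinol and expels one alkoxy group as the alcohol (the new centre of 12 is racemic and disappears here).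

**Step 6**
Reactants: 8 2-[4-(prenyloxy)phenyl]-3-[2-(trimethylsilyl)ethoxy]-4H-pyran-4-one; 13 3-[2-(trimethylsilyl)ethoxy]cyclobut-3-ene-1,2-dione
Product: 15 4-hydroxy-4-{4-oxo-6-[4-(prenyloxy)phenyl]-5-[2-(trimethylsilyl)ethoxy]-4H-pyran-2-yl}-3-[2-(trimethylsilyl)ethoxy]cyclobut-2-en-1-one (racemic), via C6-magnesiated pyranone 14 (not isolated)
Conditions: TMPMgCl·LiCl (1.05 equiv), THF, −40 °C; 13, −78 °C; aq NH4Cl
Reagents that add atoms: none
Why: Deprotonative magnesiation and carbonyl 1,2-addition: C6–H is the only C–H left next to the ring oxygen (the counterpart of C2–H in chromones), and the organomagnesium should add to the ketone-like carbonyl attached to the alkoxy-bearing carbon, not to the vinylogous-ester carbonyl, which fixes the later order O8, O7, H6, O5; the carbinol centre forms without control, as the racemate.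

**Step 7**
Reactants: 15 4-hydroxy-4-{4-oxo-6-[4-(prenyloxy)phenyl]-5-[2-(trimethylsilyl)ethoxy]-4H-pyran-2-yl}-3-[2-(trimethylsilyl)ethoxy]cyclobut-2-en-1-one
Product: 18 5,8-dihydroxy-2-[4-(prenyloxy)phenyl]-3,7-bis[2-(trimethylsilyl)ethoxy]-4H-chromen-4-one, via dienylketene 16 (not isolated), via ring-fused dienone 17 (not isolated)
Conditions: toluene (degassed, 0.02 M), 110 °C, Ar
Reagents that add atoms: none
Why: Heat opens the cyclobutenone by conrotatory 4π electrocyclic cleavage of the bond between the carbonyl carbon and the carbinol carbon, giving dienylketene 16, whose ketene is conjugated through the new enol double bond with the C6=C5 double bond of the pyranone. This is the Moore rearrangement known for 4-aryl-, 4-heteroaryl- and 4-alkenyl-4-hydroxycyclobutenones, here with a 4-pyranone as the unsaturated arm. Ring A closes by thermal disrotatory 6π electrocyclisation: the electrophilic ketene carbon (future C5) bonds to pyranone C5 (future C4a), the nucleophilic β-carbon of the O1 enol ether, and dienone 17 enolises to the aromatic hydroquinone, helped by the 5-OH to C4 carbonyl hydrogen bond. No stereocentre is formed and the racemic carbinol centre of 15 is erased. The step needs torquoselectivity: the hydroxyl, as a donor, rotates outward and turns the pyranonyl group inward toward the ketene, where C4a is the only carbon that can reach it because the other neighbour of C8a is O1. Degassed solvent under argon should keep the hydroquinone from oxidising to the quinone, and 110 °C is far below the temperature at which the aryl prenyl ether would undergo Claisen rearrangement.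

**Step 8**
Reactants: 18 5,8-dihydroxy-2-[4-(prenyloxy)phenyl]-3,7-bis[2-(trimethylsilyl)ethoxy]-4H-chromen-4-one
Product: 19 5-hydroxy-8-methoxy-2-[4-(prenyloxy)phenyl]-3,7-bis[2-(trimethylsilyl)ethoxy]-4H-chromen-4-one
Conditions: MeI (1.1 equiv), K2CO3, acetone, 40 °C, Ar
Reagents that add atoms: iodomethane, CI
Why: Williamson O-methylation under weak base: the 5-hydroxyl is held in a hydrogen bond to the C4 carbonyl and is much less reactive, so only the free 8-hydroxyl should be methylated, as in the classical partial methylation of 5,8-dihydroxyflavones.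

**Step 9**
Reactants: 19 5-hydroxy-8-methoxy-2-[4-(prenyloxy)phenyl]-3,7-bis[2-(trimethylsilyl)ethoxy]-4H-chromen-4-one
Product: 20 3,5,7-trihydroxy-8-methoxy-2-[4-(prenyloxy)phenyl]-4H-chromen-4-one (3,5,7-trihydroxy-8-methoxy-4'-prenyloxyflavone)
Conditions: Bu4NF (6 equiv), THF–DMF, 60 °C, Ar; aq NH4Cl
Reagents that add atoms: none
Why: Fluoride-induced β-elimination of the two β-silylethyl ethers (attack at silicon, loss of ethene) expels the 7-oxide and the 3-oxide, both stabilised leaving groups (vinylogous carboxylate and enolate next to the carbonyl), while the prenyl ether, the methyl ether and the hydrogen-bonded 5-hydroxyl are inert to fluoride.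

**Compound list**
1 | pyromeconic acid (3-hydroxy-4H-pyran-4-one) | O=c1ccocc1O | starting material
2 | 3-[2-(trimethylsilyl)ethoxy]-4H-pyran-4-one | O=c1ccocc1OCC[Si](C)(C)C | intermediate
3 | 4-iodophenol | Oc1ccc(I)cc1 | starting material
4 | prenyl bromide (1-bromo-3-methylbut-2-ene) | CC(C)=CCBr | starting material
5 | 1-iodo-4-(prenyloxy)benzene | CC(C)=CCOc1ccc(I)cc1 | intermediate
6 | {4-oxo-3-[2-(trimethylsilyl)ethoxy]-4H-pyran-2-yl}magnesium chloride (formed in the flask, not isolated) | Cl[Mg]c1occc(=O)c1OCC[Si](C)(C)C | intermediate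
7 | {4-oxo-3-[2-(trimethylsilyl)ethoxy]-4H-pyran-2-yl}zinc chloride (formed in the flask, not isolated) | Cl[Zn]c1occc(=O)c1OCC[Si](C)(C)C | intermediate
8 | 2-[4-(prenyloxy)phenyl]-3-[2-(trimethylsilyl)ethoxy]-4H-pyran-4-one | O=c1ccoc(-c2ccc(OCC=C(C)C)cc2)c1OCC[Si](C)(C)C | intermediate
9 | squaric acid (3,4-dihydroxycyclobut-3-ene-1,2-dione) | O=c1c(O)c(O)c1=O | starting material
10 | squaryl dichloride (3,4-dichlorocyclobut-3-ene-1,2-dione; not isolated) | O=C1C(=O)C(Cl)=C1Cl | intermediate
11 | 3,4-bis[2-(trimethylsilyl)ethoxy]cyclobut-3-ene-1,2-dione | O=C1C(=O)C(OCC[Si](C)(C)C)=C1OCC[Si](C)(C)C | intermediate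
12 | 4-hydroxy-2,3-bis[2-(trimethylsilyl)ethoxy]cyclobut-2-en-1-one (racemic, one enantiomer drawn; not isolated) | O=C1C(OCC[Si](C)(C)C)=C(OCC[Si](C)(C)C)[C@@H]1O | intermediate
13 | 3-[2-(trimethylsilyl)ethoxy]cyclobut-3-ene-1,2-dione | O=C1C=C(OCC[Si](C)(C)C)C1=O | intermediate
14 | {4-oxo-6-[4-(prenyloxy)phenyl]-5-[2-(trimethylsilyl)ethoxy]-4H-pyran-2-yl}magnesium chloride (formed in the flask, not isolated) | Cl[Mg]c1cc(=O)c(OCC[Si](C)(C)C)c(-c2ccc(OCC=C(C)C)cc2)o1 | intermediate
15 | 4-hydroxy-4-{4-oxo-6-[4-(prenyloxy)phenyl]-5-[2-(trimethylsilyl)ethoxy]-4H-pyran-2-yl}-3-[2-(trimethylsilyl)ethoxy]cyclobut-2-en-1-one (racemic, one enantiomer drawn) | O=C1C=C(OCC[Si](C)(C)C)[C@]1(O)c1cc(=O)c(OCC[Si](C)(C)C)c(-c2ccc(OCC=C(C)C)cc2)o1 | intermediate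
16 | (3Z)-4-hydroxy-4-{4-oxo-6-[4-(prenyloxy)phenyl]-5-[2-(trimethylsilyl)ethoxy]-4H-pyran-2-yl}-3-[2-(trimethylsilyl)ethoxy]buta-1,3-dien-1-one (dienylketene, pyranonyl cis to the ketene; not isolated) | O=C=C/C(OCC[Si](C)(C)C)=C(/O)c1cc(=O)c(OCC[Si](C)(C)C)c(-c2ccc(OCC=C(C)C)cc2)o1 | intermediate
17 | 8-hydroxy-2-[4-(prenyloxy)phenyl]-3,7-bis[2-(trimethylsilyl)ethoxy]-4aH-chromene-4,5-dione (racemic, one enantiomer drawn; not isolated) | O=C1C=C(OCC[Si](C)(C)C)C(O)=C2OC(-c3ccc(OCC=C(C)C)cc3)=C(OCC[Si](C)(C)C)C(=O)[C@@H]12 | intermediate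
18 | 5,8-dihydroxy-2-[4-(prenyloxy)phenyl]-3,7-bis[2-(trimethylsilyl)ethoxy]-4H-chromen-4-one | C[Si](C)(C)CCOc1cc(O)c2c(=O)c(OCC[Si](C)(C)C)c(-c3ccc(OCC=C(C)C)cc3)oc2c1O | intermediate
19 | 5-hydroxy-8-methoxy-2-[4-(prenyloxy)phenyl]-3,7-bis[2-(trimethylsilyl)ethoxy]-4H-chromen-4-one | COc1c(OCC[Si](C)(C)C)cc(O)c2c(=O)c(OCC[Si](C)(C)C)c(-c3ccc(OCC=C(C)C)cc3)oc12 | intermediate
20 | 3,5,7-trihydroxy-8-methoxy-4'-prenyloxyflavone | COc1c(O)cc(O)c2c(=O)c(O)c(-c3ccc(OCC=C(C)C)cc3)oc12 | target

**Step count and risks**
Total: 9 steps. Longest linear sequence: 6 steps (steps 1, 3, 6, 7, 8, 9 from pyromeconic acid; equally steps 4, 5, 6, 7, 8, 9 from squaric acid).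

Steps most likely to fail:

1. Step 7. The free tertiary hydroxyl may trap the ketene before the 6π closure, and the electron-rich hydroquinone may be oxidised to the 5,8-quinone by traces of oxygen at 110 °C or on purification. The fallback sets out from 15 and returns at 19. The carbinol is first capped with MeI and Ag2O in MeCN at rt to give 4-methoxy-4-{4-oxo-6-[4-(prenyloxy)phenyl]-5-[2-(trimethylsilyl)ethoxy]-4H-pyran-2-yl}-3-[2-(trimethylsilyl)ethoxy]cyclobut-2-en-1-one F1. Heating F1 in toluene at 110 °C should run the same opening and closure, with the methoxy group rotating outward as the donor, and give the 8-methyl ether 19 directly. This is the known thermolysis of 4-alkoxycyclobutenones to monoprotected hydroquinones; neither the free hydroquinone 18 nor the selective methylation of step 8 is then needed.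

2. Step 6. The magnesiated pyranone is generated beside tetramethylpiperidine and residual amide base and then meets a dione with a free vinylic C–H. Proton transfer, conjugate addition at that carbon, or slow self-addition of 14 during the metalation could each drain the adduct. The fallback sets out from 8 and returns at 14. It separates metalation from addition: the magnesium species is quenched with I2 at −40 °C to give 6-iodo-2-[4-(prenyloxy)phenyl]-3-[2-(trimethylsilyl)ethoxy]-4H-pyran-4-one F2, which is purified. Iodine–magnesium exchange with iPrMgCl·LiCl in THF at −78 °C then regenerates 14 within minutes, free of amine and excess base, and 14 is added to 13 as before.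

3. Step 3. Metalation could occur at C6 instead of C2, the metalated pyranone could ring-open, or the catalyst could be consumed by ionisation of the prenyl ether. The fallback sets out from 1 (and uses 5) and returns at 8; it replaces C–H metalation by electrophilic halogenation. NBS in MeCN at 0 °C brominates the enol position next to the hydroxyl to give 2-bromo-3-hydroxy-4H-pyran-4-one F3. Mitsunobu etherification as in step 1 gives 2-bromo-3-[2-(trimethylsilyl)ethoxy]-4H-pyran-4-one F4. Iodide 5 is converted by Miyaura borylation (B2pin2, PdCl2(dppf), KOAc, dioxane, 80 °C) into 4,4,5,5-tetramethyl-2-[4-(prenyloxy)phenyl]-1,3,2-dioxaborolane F5. Suzuki–Miyaura coupling of F4 with F5 (Pd(OAc)2, SPhos, K3PO4, toluene–water, 60 °C) should then give 8.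

**Further compounds**
F1 | step 7 | 4-methoxy-4-{4-oxo-6-[4-(prenyloxy)phenyl]-5-[2-(trimethylsilyl)ethoxy]-4H-pyran-2-yl}-3-[2-(trimethylsilyl)ethoxy]cyclobut-2-en-1-one (racemic, one enantiomer drawn) | O=C1C=C(OCC[Si](C)(C)C)[C@]1(OC)c1cc(=O)c(OCC[Si](C)(C)C)c(-c2ccc(OCC=C(C)C)cc2)o1
F2 | step 6 | 6-iodo-2-[4-(prenyloxy)phenyl]-3-[2-(trimethylsilyl)ethoxy]-4H-pyran-4-one | Ic1cc(=O)c(OCC[Si](C)(C)C)c(-c2ccc(OCC=C(C)C)cc2)o1
F3 | step 3 | 2-bromo-3-hydroxy-4H-pyran-4-one | O=c1ccoc(Br)c1O
F4 | step 3 | 2-bromo-3-[2-(trimethylsilyl)ethoxy]-4H-pyran-4-one | O=c1ccoc(Br)c1OCC[Si](C)(C)C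
F5 | step 3 | 4,4,5,5-tetramethyl-2-[4-(prenyloxy)phenyl]-1,3,2-dioxaborolane | CC(C)=CCOc1ccc(B2OC(C)(C)C(C)(C)O2)cc1
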